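**Strategy.** The target is disconnected to a cis-fused α-methylene-γ-butyrolactone spanning C2–C3 of dihydrofuran ring B. The C3 oxygen and the formyl carbon on Cα (the acrolein carbon on C2) are cis and 1,4-related, so acetate and aldehyde together are one opened lactone. A single titanium-mediated carbonylative cyclization of a salicylaldehyde allenyl ether forms C2–C3, Cα–C(=O) and the acyl–O bond, closing ring B and the lactone and setting both ring stereocentres. The precursor is 2-(allenyloxy)-5-[(1R)-1-(triethylsilyloxy)ethyl]benzaldehyde. It is made from methyl 5-acetylsalicylate, so that the phenol is alkylated before the benzylic centre is created and the aldehyde carbon is carried as an ester.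

Key step: step 7

Remark: locants are those of 2,3-dihydro-1-benzofuran (ring A = benzene ring, ring B = dihydrofuran ring, ring C = the lactone of 10; Cα = the carbon on C2; C1′–C3′ = allene carbons counted from oxygen); EBTHI = ethylene-1,2-bis(η5-4,5,6,7-tetrahydro-1-indenyl), whose sense of induction cannot be predicted here, so the (S,S) complex is written provisionally and its mirror image is to be used if the first run delivers the (3aR,8bR) series.

Step 1
Reactants: 1 methyl 5-acetyl-2-hydroxybenzoate; 2 propargyl bromide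
Product: 3 methyl 5-acetyl-2-(prop-2-yn-1-yloxy)benzoate
Conditions: K2CO3 (1.5 equiv), DMF, 50 °C
Reagents that add atoms: propargyl bromide (C#CCBr)
Why: Williamson etherification, in which the salicylate phenoxide is alkylated by the primary propargylic bromide (SN2); alkylating first means that no free phenol stands para to the benzylic centre once it exists.

Step 2
Reactants: 3 methyl 5-acetyl-2-(prop-2-yn-1-yloxy)benzoate
Product: 4 methyl 5-[(1R)-1-hydroxyethyl]-2-(prop-2-yn-1-yloxy)benzoate
Conditions: RuCl(p-cymene)[(R,R)-TsDPEN] (1 mol%), HCO2H/Et3N (5:2), 30 °C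
Reagents that add atoms: none
Why: Noyori asymmetric transfer hydrogenation of an aryl methyl ketone, in which the (R,R)-diamine complex of divalent ruthenium delivers hydride through its six-membered outer-sphere transition state to the face that gives the (R)-carbinol (as with acetophenone), the ester being inert and the remote terminal alkyne not being engaged at this temperature.

Step 3
Reactants: 4 methyl 5-[(1R)-1-hydroxyethyl]-2-(prop-2-yn-1-yloxy)benzoate
Product: 5 methyl 2-(prop-2-yn-1-yloxy)-5-[(1R)-1-(triethylsilyloxy)ethyl]benzoate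
Conditions: Et3SiCl, imidazole, CH2Cl2, 0 °C → rt
Reagents that add atoms: chlorotriethylsilane (CC[Si](Cl)(CC)CC)
Why: Imidazole-promoted silyl ether formation at the only hydroxyl group, giving a TES ether that should withstand hydride, catalytic alkoxide, MnO2 and the titanium step and can later be removed with buffered fluoride.

Step 4
Reactants: 5 methyl 2-(prop-2-yn-1-yloxy)-5-[(1R)-1-(triethylsilyloxy)ethyl]benzoate
Product: 6 {2-(prop-2-yn-1-yloxy)-5-[(1R)-1-(triethylsilyloxy)ethyl]phenyl}methanol
Conditions: i-Bu2AlH (2.5 equiv), CH2Cl2, −78 → 0 °C; aq. KNaC4H4O6 (potassium sodium tartrate)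
Reagents that add atoms: none
Why: Hydride reduction of the methyl ester to the primary benzylic alcohol, with the silyl ether and the propargyl ether untouched at low temperature.

Step 5
Reactants: 6 {2-(prop-2-yn-1-yloxy)-5-[(1R)-1-(triethylsilyloxy)ethyl]phenyl}methanol
Product: 7 {2-(propa-1,2-dien-1-yloxy)-5-[(1R)-1-(triethylsilyloxy)ethyl]phenyl}methanol
Conditions: KOt-Bu (0.3 equiv), THF, 0 °C → rt; aq. NH4Cl as soon as 6 is consumed
Reagents that add atoms: none
Why: Base-catalysed propargyl-to-allenyl prototropic isomerization, which for aryl propargyl ethers favours the oxygen-conjugated allene at room temperature; at the alcohol oxidation level the transient carbanion has no ortho electrophile, and the low base loading and temperature should keep the alkoxide from adding to the allene.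

Step 6
Reactants: 7 {2-(propa-1,2-dien-1-yloxy)-5-[(1R)-1-(triethylsilyloxy)ethyl]phenyl}methanol
Product: 8 2-(propa-1,2-dien-1-yloxy)-5-[(1R)-1-(triethylsilyloxy)ethyl]benzaldehyde
Conditions: MnO2 (activated, 10 equiv), CH2Cl2, rt
Reagents that add atoms: none
Why: MnO2 oxidation of a benzylic alcohol under neutral heterogeneous conditions, which should stop at the aryl aldehyde and leave the acid-sensitive allenyl ether and the TES ether intact.

Step 7
Reactants: 8 2-(propa-1,2-dien-1-yloxy)-5-[(1R)-1-(triethylsilyloxy)ethyl]benzaldehyde; 9 carbon monoxide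
Product: 10 (3aS,8bS)-3-methylidene-7-[(1R)-1-(triethylsilyloxy)ethyl]-3a,8b-dihydrofuro[3,2-b][1]benzofuran-2(3H)-one
Conditions: (S,S)-(EBTHI)Ti(CO)2 (20 mol%), PMe3 (40 mol%), CO (1.2 atm), toluene, 90 °C
Reagents that add atoms: carbon monoxide ([C-]#[O+])
Why: Proposed new method: after loss of CO the divalent titanocene binds the aldehyde and the oxygen-substituted C1′=C2′ bond of the allene and undergoes oxidative cyclization to an oxatitanacyclopentane, which forms C2–C3 and closes ring B in a 5-exo mode (both reacting π bonds exocyclic to the new ring, tether C3a–C7a–O1); CO then inserts into the Ti–alkenyl bond at Cα, and C–O reductive elimination from the six-membered acyl alkoxide contracts it to the five-membered lactone ring C and returns the dicarbonyl. The closest known reactions are titanocene-catalysed hetero-Pauson–Khand cyclocarbonylations of tethered alkene–aryl ketones, including EBTHI-controlled enantioselective cases, and Ru3(CO)12- or Mo(CO)6-mediated cyclocarbonylations of allene–aldehydes to cis-fused α-methylene-γ-butyrolactones; an aryl allenyl ether has not been used in either, least of all enantioselectively. C3 is set in the oxidative cyclization by the twofold-symmetric ansa ligand, which must distinguish the two aldehyde faces because the remote (R) centre exerts no control, and C2 follows from C3 since a 5/5 bicycle can only be cis-fused. The step needs reaction at the proximal and not the distal allene π bond, which the three-atom tether secures because only the proximal bond gives a five-membered ring B while keeping the methylene exocyclic; it also needs the carbonyl group to enter the titanium cycle, for which the conjugated aryl aldehyde resembles the aryl ketones that are known to turn over.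

Step 8
Reactants: 10 (3aS,8bS)-3-methylidene-7-[(1R)-1-(triethylsilyloxy)ethyl]-3a,8b-dihydrofuro[3,2-b][1]benzofuran-2(3H)-one
Product: 11 2-{(2S,3S)-3-hydroxy-5-[(1R)-1-(triethylsilyloxy)ethyl]-2,3-dihydro-1-benzofuran-2-yl}-N-methoxy-N-methylprop-2-enamide
Conditions: AlMe3, MeNH(OMe), CH2Cl2, 0 °C (gives Me2AlN(OMe)Me); then 10, 0 °C → rt; aq. KNaC4H4O6 (potassium sodium tartrate)
Reagents that add atoms: N,O-dimethylhydroxylamine (CNOC)
Why: Weinreb aminolysis of a lactone, in which the aluminium amide activates the lactone carbonyl and delivers nitrogen in a 1,2 and not a conjugate sense, opening ring C to the γ-hydroxy N-methoxy-N-methylamide with C2 and C3 untouched; the crude product is to be acetylated at once to forestall relactonization.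

Step 9
Reactants: 11 2-{(2S,3S)-3-hydroxy-5-[(1R)-1-(triethylsilyloxy)ethyl]-2,3-dihydro-1-benzofuran-2-yl}-N-methoxy-N-methylprop-2-enamide
Product: 12 (2S,3S)-2-{3-[methoxy(methyl)amino]-3-oxoprop-1-en-2-yl}-5-[(1R)-1-(triethylsilyloxy)ethyl]-2,3-dihydro-1-benzofuran-3-yl acetate
Conditions: Ac2O, pyridine, DMAP (5 mol%), CH2Cl2, 0 °C
Reagents that add atoms: acetic anhydride (CC(=O)OC(C)=O)
Why: O-Acylation of the secondary benzylic alcohol, which fixes the opened form and installs the C3 acetate of the target with retention at C3.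

Step 10
Reactants: 12 (2S,3S)-2-{3-[methoxy(methyl)amino]-3-oxoprop-1-en-2-yl}-5-[(1R)-1-(triethylsilyloxy)ethyl]-2,3-dihydro-1-benzofuran-3-yl acetate
Product: 13 (2S,3S)-5-[(1R)-1-hydroxyethyl]-2-{3-[methoxy(methyl)amino]-3-oxoprop-1-en-2-yl}-2,3-dihydro-1-benzofuran-3-yl acetate
Conditions: HF·pyridine, pyridine, THF, 0 °C
Reagents that add atoms: none
Why: Fluoride-mediated silyl ether cleavage, in which buffered HF·pyridine should remove the TES group through the strong Si–F bond without ionizing the benzylic C–O bonds or touching the acetate and the amide.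

Step 11
Reactants: 13 (2S,3S)-5-[(1R)-1-hydroxyethyl]-2-{3-[methoxy(methyl)amino]-3-oxoprop-1-en-2-yl}-2,3-dihydro-1-benzofuran-3-yl acetate; 14 angelic acid
Product: 16 (1R)-1-[(2S,3S)-3-acetoxy-2-{3-[methoxy(methyl)amino]-3-oxoprop-1-en-2-yl}-2,3-dihydro-1-benzofuran-5-yl]ethyl (2Z)-2-methylbut-2-enoate, via angelic 2,4,6-trichlorobenzoic anhydride 15 (not isolated)
Conditions: 14, 2,4,6-Cl3C6H2COCl, Et3N, toluene, rt; then 13, 75 °C
Reagents that add atoms: angelic acid (C/C=C(/C)C(=O)O)
Why: Yamaguchi-type mixed-anhydride esterification run without a nucleophilic amine catalyst, in which the hindered trichlorobenzoyl carbonyl directs the alcohol to the angeloyl carbonyl and the absence of DMAP avoids the addition–elimination pathway that turns angelates into tiglates, so the Z geometry and the (R) centre (acylation at oxygen) are retained.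

Step 12
Reactants: 16 (1R)-1-[(2S,3S)-3-acetoxy-2-{3-[methoxy(methyl)amino]-3-oxoprop-1-en-2-yl}-2,3-dihydro-1-benzofuran-5-yl]ethyl (2Z)-2-methylbut-2-enoate
Product: 17 (1R)-1-[(2S,3S)-3-acetoxy-2-(3-oxoprop-1-en-2-yl)-2,3-dihydro-1-benzofuran-5-yl]ethyl (2Z)-2-methylbut-2-enoate
Conditions: Cp2Zr(H)Cl (1.5 equiv), THF, rt, 15 min; filtration through silica gel
Reagents that add atoms: none
Why: Schwartz-reagent reduction of a tertiary amide, in which hydrozirconation of the amide carbonyl gives a zirconated N,O-hemiaminal that persists until work-up and then releases the aldehyde; this is faster than hydrozirconation of a 1,1-disubstituted alkene and does not reduce esters.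

**Compound list**

1 | methyl 5-acetyl-2-hydroxybenzoate (methyl 5-acetylsalicylate) | COC(=O)c1cc(C(C)=O)ccc1O | starting material
2 | propargyl bromide (3-bromoprop-1-yne) | C#CCBr | starting material
3 | methyl 5-acetyl-2-(prop-2-yn-1-yloxy)benzoate | COC(=O)c1cc(C(C)=O)ccc1OCC#C | intermediate
4 | methyl 5-[(1R)-1-hydroxyethyl]-2-(prop-2-yn-1-yloxy)benzoate | COC(=O)c1cc([C@@H](C)O)ccc1OCC#C | intermediate
5 | methyl 2-(prop-2-yn-1-yloxy)-5-[(1R)-1-(triethylsilyloxy)ethyl]benzoate | COC(=O)c1cc([C@@H](C)O[Si](CC)(CC)CC)ccc1OCC#C | intermediate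
6 | {2-(prop-2-yn-1-yloxy)-5-[(1R)-1-(triethylsilyloxy)ethyl]phenyl}methanol | OCc1cc([C@@H](C)O[Si](CC)(CC)CC)ccc1OCC#C | intermediate
7 | {2-(propa-1,2-dien-1-yloxy)-5-[(1R)-1-(triethylsilyloxy)ethyl]phenyl}methanol | OCc1cc([C@@H](C)O[Si](CC)(CC)CC)ccc1OC=C=C | intermediate
8 | 2-(propa-1,2-dien-1-yloxy)-5-[(1R)-1-(triethylsilyloxy)ethyl]benzaldehyde | O=Cc1cc([C@@H](C)O[Si](CC)(CC)CC)ccc1OC=C=C | intermediate
9 | carbon monoxide | [C-]#[O+] | starting material
10 | (3aS,8bS)-3-methylidene-7-[(1R)-1-(triethylsilyloxy)ethyl]-3a,8b-dihydrofuro[3,2-b][1]benzofuran-2(3H)-one | C=C1C(=O)O[C@H]2c3cc([C@@H](C)O[Si](CC)(CC)CC)ccc3O[C@@H]12 | intermediate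
11 | 2-{(2S,3S)-3-hydroxy-5-[(1R)-1-(triethylsilyloxy)ethyl]-2,3-dihydro-1-benzofuran-2-yl}-N-methoxy-N-methylprop-2-enamide | C=C(C(=O)N(C)OC)[C@@H]1Oc2ccc([C@@H](C)O[Si](CC)(CC)CC)cc2[C@@H]1O | intermediate
12 | (2S,3S)-2-{3-[methoxy(methyl)amino]-3-oxoprop-1-en-2-yl}-5-[(1R)-1-(triethylsilyloxy)ethyl]-2,3-dihydro-1-benzofuran-3-yl acetate | C=C(C(=O)N(C)OC)[C@@H]1Oc2ccc([C@@H](C)O[Si](CC)(CC)CC)cc2[C@@H]1OC(C)=O | intermediate
13 | (2S,3S)-5-[(1R)-1-hydroxyethyl]-2-{3-[methoxy(methyl)amino]-3-oxoprop-1-en-2-yl}-2,3-dihydro-1-benzofuran-3-yl acetate | C=C(C(=O)N(C)OC)[C@@H]1Oc2ccc([C@@H](C)O)cc2[C@@H]1OC(C)=O | intermediate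
14 | angelic acid ((2Z)-2-methylbut-2-enoic acid) | C/C=C(/C)C(=O)O | starting material
15 | angelic 2,4,6-trichlorobenzoic anhydride | C/C=C(/C)C(=O)OC(=O)c1c(Cl)cc(Cl)cc1Cl | intermediate
16 | (1R)-1-[(2S,3S)-3-acetoxy-2-{3-[methoxy(methyl)amino]-3-oxoprop-1-en-2-yl}-2,3-dihydro-1-benzofuran-5-yl]ethyl (2Z)-2-methylbut-2-enoate | C=C(C(=O)N(C)OC)[C@@H]1Oc2ccc([C@@H](C)OC(=O)/C(C)=C\C)cc2[C@@H]1OC(C)=O | intermediate
17 | (1R)-1-[(2S,3S)-3-acetoxy-2-(3-oxoprop-1-en-2-yl)-2,3-dihydro-1-benzofuran-5-yl]ethyl (2Z)-2-methylbut-2-enoate | C=C(C=O)[C@@H]1Oc2ccc([C@@H](C)OC(=O)/C(C)=C\C)cc2[C@@H]1OC(C)=O | target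

Total step count: 12. Longest linear sequence: 12 steps (1 → 17).

**Steps most likely to fail**

1. Step 7 (proposed new method). The cyclocarbonylation may stall because the strong titanium–oxygen bond resists turnover. It may also engage the distal π bond, lose the aryloxy group by β-elimination from the titanacycle, or proceed with poor or opposite facial selectivity. Fallback with known chemistry: setting out from aldehyde 8, the non-asymmetric cyclocarbonylation of allene–aldehydes with Ru3(CO)12 (2 mol%) under CO (10 atm) in dioxane at 120 °C is applied. It should give the same cis-fused methylene lactone but without facial control, that is 10 together with the ring-epimeric (3aR,8bR) lactone F1. Because of the fixed (R) side-chain centre the two are diastereomers, to be separated by preparative HPLC, and the route is rejoined at 10. Absolute control is thus exchanged for a separation.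

2. Step 12. The reduction may fail through competing hydrozirconation of the 1,1-disubstituted alkene or attack on the two esters. The enal may also be lost on work-up by conjugate addition of the liberated amine, with displacement of the allylic aryloxy group. Fallback: setting out from lactone 10, i-Bu2AlH (3 equiv, CH2Cl2, −78 → 0 °C) should reduce the lactone to the allylic diol F2. TBDPSCl/imidazole (CH2Cl2, 0 °C) then silylates the primary hydroxyl selectively to the primary TBDPS ether F3, and Ac2O/pyridine gives the C3 acetate F4. HF·pyridine/pyridine (THF, 0 °C) removes only the TES group to give the side-chain alcohol F5, and angeloylation as in step 11 (through 15) gives the angelate F6. HF·pyridine (THF, rt) then removes the TBDPS group to give the allylic alcohol F7, and MnO2 (CH2Cl2, rt) oxidizes it to the enal, rejoining the route at target 17. This path avoids both the amide and the hydride transfer to it.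

3. Step 11. The angeloyl unit may isomerize from Z to E during acyl activation, and acylation without a nucleophilic catalyst may be sluggish. Fallback: setting out from alcohol 13, esterification with 2-[bis(2,2,2-trifluoroethoxy)phosphoryl]propanoic acid (DCC, DMAP cat., CH2Cl2, 0 °C), an acid with no alkene geometry to lose, gives the phosphonopropanoate F8. Still–Gennari olefination with acetaldehyde (KN(SiMe3)2, 18-crown-6, THF, −78 °C) then builds the trisubstituted alkene under kinetic Z control and returns to 16.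

**Further compounds**

F1 | step 7 | (3aR,8bR)-3-methylidene-7-[(1R)-1-(triethylsilyloxy)ethyl]-3a,8b-dihydrofuro[3,2-b][1]benzofuran-2(3H)-one | C=C1C(=O)O[C@@H]2c3cc([C@@H](C)O[Si](CC)(CC)CC)ccc3O[C@H]12
F2 | step 12 | (2S,3S)-2-(3-hydroxyprop-1-en-2-yl)-5-[(1R)-1-(triethylsilyloxy)ethyl]-2,3-dihydro-1-benzofuran-3-ol | C=C(CO)[C@@H]1Oc2ccc([C@@H](C)O[Si](CC)(CC)CC)cc2[C@@H]1O
F3 | step 12 | (2S,3S)-2-{3-[tert-butyl(diphenyl)silyloxy]prop-1-en-2-yl}-5-[(1R)-1-(triethylsilyloxy)ethyl]-2,3-dihydro-1-benzofuran-3-ol | C=C(CO[Si](c1ccccc1)(c1ccccc1)C(C)(C)C)[C@@H]1Oc2ccc([C@@H](C)O[Si](CC)(CC)CC)cc2[C@@H]1O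
F4 | step 12 | (2S,3S)-2-{3-[tert-butyl(diphenyl)silyloxy]prop-1-en-2-yl}-5-[(1R)-1-(triethylsilyloxy)ethyl]-2,3-dihydro-1-benzofuran-3-yl acetate | C=C(CO[Si](c1ccccc1)(c1ccccc1)C(C)(C)C)[C@@H]1Oc2ccc([C@@H](C)O[Si](CC)(CC)CC)cc2[C@@H]1OC(C)=O
F5 | step 12 | (2S,3S)-2-{3-[tert-butyl(diphenyl)silyloxy]prop-1-en-2-yl}-5-[(1R)-1-hydroxyethyl]-2,3-dihydro-1-benzofuran-3-yl acetate | C=C(CO[Si](c1ccccc1)(c1ccccc1)C(C)(C)C)[C@@H]1Oc2ccc([C@@H](C)O)cc2[C@@H]1OC(C)=O
F6 | step 12 | (1R)-1-[(2S,3S)-3-acetoxy-2-{3-[tert-butyl(diphenyl)silyloxy]prop-1-en-2-yl}-2,3-dihydro-1-benzofuran-5-yl]ethyl (2Z)-2-methylbut-2-enoate | C=C(CO[Si](c1ccccc1)(c1ccccc1)C(C)(C)C)[C@@H]1Oc2ccc([C@@H](C)OC(=O)/C(C)=C\C)cc2[C@@H]1OC(C)=O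
F7 | step 12 | (1R)-1-[(2S,3S)-3-acetoxy-2-(3-hydroxyprop-1-en-2-yl)-2,3-dihydro-1-benzofuran-5-yl]ethyl (2Z)-2-methylbut-2-enoate | C=C(CO)[C@@H]1Oc2ccc([C@@H](C)OC(=O)/C(C)=C\C)cc2[C@@H]1OC(C)=O
F8 | step 11 | (1R)-1-[(2S,3S)-3-acetoxy-2-{3-[methoxy(methyl)amino]-3-oxoprop-1-en-2-yl}-2,3-dihydro-1-benzofuran-5-yl]ethyl 2-[bis(2,2,2-trifluoroethoxy)phosphoryl]propanoate | C=C(C(=O)N(C)OC)[C@@H]1Oc2ccc([C@@H](C)OC(=O)C(C)P(=O)(OCC(F)(F)F)OCC(F)(F)F)cc2[C@@H]1OC(C)=O
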